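The ten-membered carbocycle is cut at C6-C7. The C6 carbinol lies between C7, whose isopropyl group (C11-C13) is a reduced isopropenyl unit, and the C4-C5 oxirane, which maps back onto an alkyne. This array is the retron of a propargylic [2,3]-Wittig shift. The precursor is a 13-membered ether ring in which oxygen links propargylic C6 to allylic C12 of a Z C7=C11 alkene, with the (3S)-hydroxyl and the E C1=C10 alkene already in place. One operation contracts thirteen ring members to ten, forms C6-C7, sets C6 and C7, and releases the C6 hydroxyl that later guides methylation at C4 and epoxidation.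

Key step: step 10

Atom labels: C1 to C15 are the germacrane positions of the target and are used for all intermediates. They are the C1=C10 alkene, C3 angelate carbon, C4-C5 oxirane, C6 acetate carbon, C7 isopropyl carbon, C11-C13 isopropyl, C14 on C10 and C15 on C4.

Assumption: the (R,R) form of ProPhenol (step 7) is taken to give the configuration drawn; it is sold in either mirror-image form, so the antipode is substituted if the first run (MTPA esters of the step 7 product) shows the opposite sense. The lithium amide (step 10), also sold in either form, is used as the enantiomer that gives the configuration drawn, checked by correlation of the step 10 product with that of step 7.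

Step 1
Reactants: 1 pent-4-yn-1-ol
Product: 2 pent-4-ynal
Conditions: TEMPO (10 mol %), PhI(OAc)2 (1.1 equiv), CH2Cl2, rt; washed, concentrated cold, used as a solution
Reagents that add atoms: none
Why: The TEMPO oxoammonium oxidation takes a primary alcohol to the aldehyde and no further, leaves the terminal alkyne alone and creates no stereocentre.

Step 2
Reactants: 2 pent-4-ynal; 3 ethyl 2-[bis(2,2,2-trifluoroethoxy)phosphoryl]propanoate
Product: 5 ethyl (Z)-2-methylhept-2-en-6-ynoate, via potassium phosphonate carbanion 4 (not isolated)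
Conditions: 3, KN(SiMe3)2, 18-crown-6, THF, -78 °C; then 2, -78 °C
Reagents that add atoms: none
Why: In the Still-Gennari olefination the electron-poor trifluoroethyl phosphonate with a crown-separated potassium ion eliminates faster than its adducts equilibrate, which gives the Z trisubstituted enoate (C8 cis to the ester carbon C12), and the base is spent on 3 before the alkyne C-H meets it.

Step 3
Reactants: 5 ethyl (Z)-2-methylhept-2-en-6-ynoate
Product: 6 (Z)-2-methylhept-2-en-6-yn-1-ol
Conditions: i-Bu2AlH (2.5 equiv), CH2Cl2, -78 °C; aq. potassium sodium tartrate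
Reagents that add atoms: none
Why: 1,2-Reduction of the enoate by i-Bu2AlH gives the allylic alcohol without touching the alkene geometry or the alkyne.

Step 4
Reactants: 6 (Z)-2-methylhept-2-en-6-yn-1-ol
Product: 7 (Z)-2-methylhept-2-en-6-yn-1-ol tert-butyldimethylsilyl ether
Conditions: TBSCl, imidazole, CH2Cl2, 0 °C to rt
Reagents that add atoms: tert-butyldimethylsilyl chloride CC(C)(C)[Si](C)(C)Cl
Why: Imidazole-promoted silylation masks the C12 hydroxyl with a group that withstands Me3Al, n-BuLi, the periodinane and Me2Zn and later leaves under mild acid.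

Step 5
Reactants: 7 (Z)-2-methylhept-2-en-6-yn-1-ol tert-butyldimethylsilyl ether; 8 oxirane
Product: 11 (3E,7Z)-9-(tert-butyldimethylsilyloxy)-4,8-dimethylnona-3,7-dien-1-ol, via (E)-alkenyldimethylalane 9 (not isolated), via lithium butyl(dimethyl)alkenylalanate 10 (not isolated)
Conditions: Me3Al (2.5 equiv), Cp2ZrCl2 (0.25 equiv), CH2Cl2, 0 °C to rt; volatiles removed; n-BuLi (1 equiv), hexane-THF, -78 to 0 °C; 8 (THF solution, 3 equiv), -78 °C to rt; aqueous work-up
Reagents that add atoms: trimethylaluminium C[Al](C)C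
Why: Zirconium-catalysed syn carboalumination (Negishi) places the new methyl C14 on C10 and aluminium on C1 on the same side, and ate complex 10 opens oxirane with retention of the alkenyl geometry, so the C1=C10 alkene is fixed as E in the open chain.

Step 6
Reactants: 11 (3E,7Z)-9-(tert-butyldimethylsilyloxy)-4,8-dimethylnona-3,7-dien-1-ol
Product: 12 (3E,7Z)-9-(tert-butyldimethylsilyloxy)-4,8-dimethylnona-3,7-dienal
Conditions: Dess-Martin periodinane (1.2 equiv), NaHCO3, CH2Cl2, 0 °C; cold neutral work-up, used the same day without chromatography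
Reagents that add atoms: none
Why: Dess-Martin oxidation under NaHCO3 buffer is fast and essentially neutral, so the beta,gamma-alkene should not move into conjugation with the aldehyde.

Step 7
Reactants: 12 (3E,7Z)-9-(tert-butyldimethylsilyloxy)-4,8-dimethylnona-3,7-dienal; 13 3-chloroprop-1-yne
Product: 15 (4S,6E,10Z)-12-(tert-butyldimethylsilyloxy)-1-chloro-7,11-dimethyldodeca-6,10-dien-2-yn-4-ol, via methyl(3-chloroprop-1-ynyl)zinc 14 (not isolated)
Conditions: 13 (3 equiv), Me2Zn (3 equiv), (R,R)-ProPhenol (20 mol %), Ph3P=O (40 mol %), toluene, rt, 1 h; then 12 added slowly, 0 to 4 °C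
Reagents that add atoms: none
Why: In the zinc-ProPhenol catalysed asymmetric alkynylation the dinuclear zinc complex holds alkynylzinc 14 and the aldehyde side by side and passes the alkynyl group to the Re face of C3, which gives the (S)-carbinol, while the weakly basic medium and slow addition of 12 limit enolisation and leave the primary chloride intact.

Step 8
Reactants: 15 (4S,6E,10Z)-12-(tert-butyldimethylsilyloxy)-1-chloro-7,11-dimethyldodeca-6,10-dien-2-yn-4-ol
Product: 16 (2Z,6E,9S)-12-chloro-2,6-dimethyldodeca-2,6-dien-10-yne-1,9-diol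
Conditions: camphorsulfonic acid (10 mol %), MeOH-CH2Cl2, 0 °C
Reagents that add atoms: none
Why: Acid-catalysed methanolysis removes the primary allylic silyl ether quickly, and avoiding fluoride excludes halide exchange at C6 and early alkoxide formation beside the propargylic chloride.

Step 9
Reactants: 16 (2Z,6E,9S)-12-chloro-2,6-dimethyldodeca-2,6-dien-10-yne-1,9-diol
Product: 18 (5S,7E,11Z)-8,12-dimethyl-1-oxacyclotrideca-7,11-dien-3-yn-5-ol, via disodium dialkoxide 17 (not isolated)
Conditions: NaH (3 equiv), n-Bu4NI (20 mol %), THF, rt, 16 added by syringe pump (final concentration 2 mM); H2O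
Reagents that add atoms: none
Why: Intramolecular Williamson etherification with iodide (Finkelstein) catalysis under pseudo-high dilution closes the 13-membered ring by SN2 attack of the C12 alkoxide on C6, the C3 alkoxide cannot reach C6 across the linear C3-C4-C5-C6 unit, and room temperature keeps the sodium 3-oxido-1,5-enyne from an oxy-Cope shift.

Step 10
Reactants: 18 (5S,7E,11Z)-8,12-dimethyl-1-oxacyclotrideca-7,11-dien-3-yn-5-ol
Product: 21 (1(10)E,3S,6S,7R)-15-norgermacra-1(10),11-dien-4-yne-3,6-diol, via C3 lithium alkoxide 19 (not isolated), via C6-lithiated alkoxide 20 (not isolated)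
Conditions: C2-symmetric [PhCH(Me)]2NLi (3.5 equiv, enantiomer giving the (6S,7R) product, from the amine and n-BuLi), THF, -78 to -20 °C; H2O; diastereomers separated by chromatography
Reagents that add atoms: none
Why: The first equivalent of amide turns the C3 hydroxyl into alkoxide 19, a further one removes a propargylic C6-H next to the ether oxygen, and carbanion 20 rearranges by a concerted suprafacial [2,3]-sigmatropic shift through a five-centre envelope in which C6-C7 forms, O-C12 breaks and the C7=C11 double bond moves to C11=C12. The closest known reaction type is the [2,3]-Wittig ring contraction of 13-membered propargylic allylic ethers to cyclodecynols, including its version with a homochiral lithium amide. The ten-membered carbocycle closes transannularly, by bond formation between two atoms already held in the 13-membered ring, so neither high dilution nor a separate medium-ring cyclisation is needed. The relative configuration of C6 and C7 (C6-O syn to C8 along the C5-C6-C7-C11 chain) follows from the Z alkene reacting with the slim alkynyl group exo, an arrangement reinforced because the short C4-C3-C2-C1-C10-C9 tether bridges C5 and C8 far more easily when they are gauche and because the C13 methyl on C11 crowds the endo alternative. The sense relative to C3 is set by the homochiral amide choosing between the diastereotopic C6 hydrogens, provided the shift outruns inversion of 20, and since C3 is already a single enantiomer any minor isomer is a separable diastereomer. Site selectivity (C6-H over the allylic C12-H) comes from the acidifying alkyne, carrying the C3 oxygen as an alkoxide shuts off its 1,4-elimination to a cumulene, and the low temperature suppresses the [1,2]-shift.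

Step 11
Reactants: 21 (1(10)E,3S,6S,7R)-15-norgermacra-1(10),11-dien-4-yne-3,6-diol
Product: 22 (1(10)E,3S,6S,7R)-3-(tert-butyldimethylsilyloxy)-15-norgermacra-1(10),11-dien-4-yn-6-ol
Conditions: TBSCl (1.05 equiv), imidazole, DMF, -20 to 0 °C
Reagents that add atoms: tert-butyldimethylsilyl chloride CC(C)(C)[Si](C)(C)Cl
Why: Kinetic silylation distinguishes the two propargylic carbinols by their neighbours, since C3 is flanked by the C2 methylene whereas C6 adjoins the branched C7, and any bis-ether or regioisomer can be returned to 21 with fluoride.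

Step 12
Reactants: 22 (1(10)E,3S,6S,7R)-3-(tert-butyldimethylsilyloxy)-15-norgermacra-1(10),11-dien-4-yn-6-ol
Product: 24 (1(10)E,4Z,3S,6S,7R)-3-(tert-butyldimethylsilyloxy)-4-iodo-15-norgermacra-1(10),4,11-trien-6-ol, via five-membered cyclic alanate 23 (not isolated)
Conditions: NaAlH2(OCH2CH2OMe)2 (2.5 equiv), THF, 0 °C; EtOAc; then I2, THF, -78 °C
Reagents that add atoms: iodine II
Why: Hydroxyl-directed trans-hydroalumination of the propargylic alcohol passes hydride from the C6 aluminate to C5 and ties aluminium to C4 in alanate 23, iodinolysis with retention then gives the alkenyl iodide with iodine cis to C6 (C3 and C6 trans on the ring), and the tetracoordinate aluminium, the poorly coordinating silyl ether and the low temperature hold back beta-elimination of the C3 oxygen to an allene.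

Step 13
Reactants: 24 (1(10)E,4Z,3S,6S,7R)-3-(tert-butyldimethylsilyloxy)-4-iodo-15-norgermacra-1(10),4,11-trien-6-ol
Product: 25 (1(10)E,4E,3S,6R,7R)-3-(tert-butyldimethylsilyloxy)germacra-1(10),4,11-trien-6-ol
Conditions: Me2CuLi (6 equiv, from MeLi and CuI), Et2O, 0 °C; basic aqueous work-up; kept below 30 °C, Et3N-washed silica
Reagents that add atoms: lithium dimethylcuprate [Li+].C[Cu-]C
Why: Cuprate cross-coupling of an alkenyl iodide (Corey-Posner type) replaces iodine by methyl C15 with retention, the C6 alkoxide formed first being harmless, so the 4E alkene with C15 cis to C6 results, and cold, base-washed handling guards this (E,E)-cyclodeca-1,5-diene against Cope rearrangement and transannular cyclisation.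

Step 14
Reactants: 25 (1(10)E,4E,3S,6R,7R)-3-(tert-butyldimethylsilyloxy)germacra-1(10),4,11-trien-6-ol
Product: 26 (1(10)E,4E,3S,6S,7R)-3-(tert-butyldimethylsilyloxy)germacra-1(10),4-dien-6-ol
Conditions: H2 (1 atm), RhCl(PPh3)3 (10 mol %), toluene-EtOH, rt, stopped after one equivalent of H2
Reagents that add atoms: none
Why: Homogeneous hydrogenation with RhCl(PPh3)3 is governed by alkene substitution, so the 1,1-disubstituted isopropenyl group is saturated while the two trisubstituted ring alkenes, which bind rhodium poorly, remain.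

Step 15
Reactants: 26 (1(10)E,4E,3S,6S,7R)-3-(tert-butyldimethylsilyloxy)germacra-1(10),4-dien-6-ol
Product: 27 (1(10)E,3S,4S,5R,6S,7R)-3-(tert-butyldimethylsilyloxy)-4,5-epoxygermacr-1(10)-en-6-ol
Conditions: VO(acac)2 (5 mol %), t-BuOOH (1.3 equiv, decane solution), CH2Cl2, 0 °C; aq. NaHCO3 quench
Reagents that add atoms: tert-butyl hydroperoxide CC(C)(C)OO
Why: In the vanadium-catalysed hydroxyl-directed epoxidation, allylic 1,3-strain between C15 and the C6 substituents keeps C6-H in the alkene plane and turns the C6 hydroxyl to the outer face of the E C4=C5 alkene while the ring blocks the inner face, so oxygen is delivered to that face to give the trans oxirane threo to C6-O, and the C1=C10 alkene, which has no allylic hydroxyl, is left alone.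

Step 16
Reactants: 27 (1(10)E,3S,4S,5R,6S,7R)-3-(tert-butyldimethylsilyloxy)-4,5-epoxygermacr-1(10)-en-6-ol
Product: 28 (1(10)E,3S,4S,5R,6S,7R)-3-(tert-butyldimethylsilyloxy)-4,5-epoxygermacr-1(10)-en-6-yl acetate
Conditions: Ac2O, Et3N, DMAP (10 mol %), CH2Cl2, 0 °C to rt
Reagents that add atoms: acetic anhydride CC(=O)OC(C)=O
Why: DMAP-catalysed acetylation esterifies the hindered C6 hydroxyl under basic conditions that spare the acid-sensitive epoxide and the C1=C10 alkene lying across the ring from it.

Step 17
Reactants: 28 (1(10)E,3S,4S,5R,6S,7R)-3-(tert-butyldimethylsilyloxy)-4,5-epoxygermacr-1(10)-en-6-yl acetate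
Product: 29 (1(10)E,3S,4R,5R,6S,7R)-4,5-epoxy-3-hydroxygermacr-1(10)-en-6-yl acetate
Conditions: n-Bu4NF-AcOH (1:1, 2 equiv), THF, 0 °C to rt
Reagents that add atoms: none
Why: Fluoride cleavage of the silyl ether, buffered with acetic acid so that no free alkoxide builds up, avoids acetate loss or migration and Payne rearrangement of the 2,3-epoxy alcohol, and it follows epoxidation so that a C3 alkoxide never faces an intact 1,5-diene (oxy-Cope).

Step 18
Reactants: 29 (1(10)E,3S,4R,5R,6S,7R)-4,5-epoxy-3-hydroxygermacr-1(10)-en-6-yl acetate; 30 angelic acid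
Product: 32 (1(10)E,3S,4R,5R,6S,7R)-6-acetoxy-4,5-epoxygermacr-1(10)-en-3-yl angelate (CNP0180504.1), via angelic 2,4,6-trichlorobenzoic anhydride 31 (not isolated)
Conditions: 30, 2,4,6-trichlorobenzoyl chloride, Et3N, toluene, rt; then 29, 75 °C, no DMAP
Reagents that add atoms: none
Why: Yamaguchi esterification through mixed anhydride 31 without a nucleophilic pyridine catalyst transfers the angeloyl group with the C3-O bond and hence the C3 configuration intact and avoids the addition-elimination path by which angelates turn into tiglates.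

Compound list
1 | pent-4-yn-1-ol | C#CCCCO | starting material
2 | pent-4-ynal | C#CCCC=O | intermediate
3 | ethyl 2-[bis(2,2,2-trifluoroethoxy)phosphoryl]propanoate | CCOC(=O)C(C)P(=O)(OCC(F)(F)F)OCC(F)(F)F | starting material
4 | potassium carbanion of 3 (not isolated) | [K+].CCOC(=O)[C-](C)P(=O)(OCC(F)(F)F)OCC(F)(F)F | intermediate
5 | ethyl (Z)-2-methylhept-2-en-6-ynoate | C#CCC/C=C(/C)C(=O)OCC | intermediate
6 | (Z)-2-methylhept-2-en-6-yn-1-ol | C#CCC/C=C(/C)CO | intermediate
7 | (Z)-2-methylhept-2-en-6-yn-1-ol tert-butyldimethylsilyl ether | C#CCC/C=C(/C)CO[Si](C)(C)C(C)(C)C | intermediate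
8 | oxirane | C1CO1 | starting material
9 | (E)-alkenyldimethylalane, Al on C1 cis to the C14 methyl on C10 (not isolated) | C[Al](C)/C=C(\C)CC/C=C(/C)CO[Si](C)(C)C(C)(C)C | intermediate
10 | lithium butyl(dimethyl)alkenylalanate derived from 9 (not isolated) | [Li+].CCCC[Al-](C)(C)/C=C(\C)CC/C=C(/C)CO[Si](C)(C)C(C)(C)C | intermediate
11 | (3E,7Z)-9-(tert-butyldimethylsilyloxy)-4,8-dimethylnona-3,7-dien-1-ol | OCC/C=C(\C)CC/C=C(/C)CO[Si](C)(C)C(C)(C)C | intermediate
12 | (3E,7Z)-9-(tert-butyldimethylsilyloxy)-4,8-dimethylnona-3,7-dienal | O=CC/C=C(\C)CC/C=C(/C)CO[Si](C)(C)C(C)(C)C | intermediate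
13 | 3-chloroprop-1-yne | C#CCCl | starting material
14 | methyl(3-chloroprop-1-ynyl)zinc (not isolated) | C[Zn]C#CCCl | intermediate
15 | (4S,6E,10Z)-12-(tert-butyldimethylsilyloxy)-1-chloro-7,11-dimethyldodeca-6,10-dien-2-yn-4-ol | O[C@H](C#CCCl)C/C=C(\C)CC/C=C(/C)CO[Si](C)(C)C(C)(C)C | intermediate
16 | (2Z,6E,9S)-12-chloro-2,6-dimethyldodeca-2,6-dien-10-yne-1,9-diol | O[C@H](C#CCCl)C/C=C(\C)CC/C=C(/C)CO | intermediate
17 | disodium dialkoxide of 16 (not isolated) | [Na+].[Na+].[O-][C@H](C#CCCl)C/C=C(\C)CC/C=C(/C)C[O-] | intermediate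
18 | (5S,7E,11Z)-8,12-dimethyl-1-oxacyclotrideca-7,11-dien-3-yn-5-ol (13-membered ether, O between C6 and C12) | O[C@H]1C/C=C(\C)CC/C=C(/C)COCC#C1 | intermediate
19 | C3 lithium alkoxide of 18 (not isolated) | [Li+].[O-][C@H]1C/C=C(\C)CC/C=C(/C)COCC#C1 | intermediate
20 | C6-lithiated C3 lithium alkoxide of 18 (not isolated) | [Li+].[O-][C@H]1C/C=C(\C)CC/C=C(/C)COC([Li])C#C1 | intermediate
21 | (1(10)E,3S,6S,7R)-15-norgermacra-1(10),11-dien-4-yne-3,6-diol, equal to (1S,4S,6E,10R)-7-methyl-10-(prop-1-en-2-yl)cyclodec-6-en-2-yne-1,4-diol | O[C@H]1C/C=C(\C)CC[C@H](C(C)=C)[C@H](O)C#C1 | intermediate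
22 | (1(10)E,3S,6S,7R)-3-(tert-butyldimethylsilyloxy)-15-norgermacra-1(10),11-dien-4-yn-6-ol | CC(C)(C)[Si](C)(C)O[C@H]1C/C=C(\C)CC[C@H](C(C)=C)[C@H](O)C#C1 | intermediate
23 | sodium cyclic alanate, five-membered ring Al-O-C6-C5=C4 with two 2-methoxyethoxy ligands (not isolated) | [Na+].COCCO[Al-]1(OCCOC)O[C@@H]2/C=C1/[C@@H](O[Si](C)(C)C(C)(C)C)C/C=C(\C)CC[C@@H]2C(C)=C | intermediate
24 | (1(10)E,4Z,3S,6S,7R)-3-(tert-butyldimethylsilyloxy)-4-iodo-15-norgermacra-1(10),4,11-trien-6-ol (iodine cis to C6) | CC(C)(C)[Si](C)(C)O[C@H]1C/C=C(\C)CC[C@H](C(C)=C)[C@H](O)/C=C1\I | intermediate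
25 | (1(10)E,4E,3S,6R,7R)-3-(tert-butyldimethylsilyloxy)germacra-1(10),4,11-trien-6-ol (C6 descriptor changes by priority only) | CC(C)(C)[Si](C)(C)O[C@H]1C/C=C(\C)CC[C@H](C(C)=C)[C@H](O)/C=C1\C | intermediate
26 | (1(10)E,4E,3S,6S,7R)-3-(tert-butyldimethylsilyloxy)germacra-1(10),4-dien-6-ol | CC(C)(C)[Si](C)(C)O[C@H]1C/C=C(\C)CC[C@H](C(C)C)[C@H](O)/C=C1\C | intermediate
27 | (1(10)E,3S,4S,5R,6S,7R)-3-(tert-butyldimethylsilyloxy)-4,5-epoxygermacr-1(10)-en-6-ol (C4 descriptor S by priority of the silyloxy branch) | CC(C)(C)[Si](C)(C)O[C@H]1C/C=C(\C)CC[C@H](C(C)C)[C@H](O)[C@H]2O[C@]12C | intermediate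
28 | (1(10)E,3S,4S,5R,6S,7R)-3-(tert-butyldimethylsilyloxy)-4,5-epoxygermacr-1(10)-en-6-yl acetate | CC(C)(C)[Si](C)(C)O[C@H]1C/C=C(\C)CC[C@H](C(C)C)[C@H](OC(C)=O)[C@H]2O[C@]12C | intermediate
29 | (1(10)E,3S,4R,5R,6S,7R)-4,5-epoxy-3-hydroxygermacr-1(10)-en-6-yl acetate | O[C@H]1C/C=C(\C)CC[C@H](C(C)C)[C@H](OC(C)=O)[C@H]2O[C@]12C | intermediate
30 | angelic acid, (Z)-2-methylbut-2-enoic acid | C/C=C(/C)C(=O)O | starting material
31 | angelic 2,4,6-trichlorobenzoic anhydride (not isolated) | C/C=C(/C)C(=O)OC(=O)c1c(Cl)cc(Cl)cc1Cl | intermediate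
32 | (1(10)E,3S,4R,5R,6S,7R)-6-acetoxy-4,5-epoxygermacr-1(10)-en-3-yl angelate, CNP0180504.1 | C/C=C(/C)C(=O)O[C@H]1C/C=C(\C)CC[C@H](C(C)C)[C@H](OC(C)=O)[C@H]2O[C@]12C | target

Total step count: 18. Longest linear sequence: 18 steps (1 to 32). Compounds 3, 8, 13 and 30 are bought and enter directly.

Steps most likely to fail

1. Step 10. The C6-C7 bond may form on the wrong face of the C7=C11 alkene relative to C3 (poor or reversed facial selectivity). The C3 alkoxide lies four atoms from C6, and its own bias may oppose that of the amide. In the fallback, C3 is made with the opposite configuration, so that substrate and amide cooperate, and is inverted after the ring contraction.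
   - The fallback sets out from 12. Step 7 run with (S,S)-ProPhenol should give (4R,6E,10Z)-12-(tert-butyldimethylsilyloxy)-1-chloro-7,11-dimethyldodeca-6,10-dien-2-yn-4-ol F1.
   - The conditions of steps 8 and 9 lead to (2Z,6E,9R)-12-chloro-2,6-dimethyldodeca-2,6-dien-10-yne-1,9-diol F2 and then to (5R,7E,11Z)-8,12-dimethyl-1-oxacyclotrideca-7,11-dien-3-yn-5-ol F3.
   - The same enantiomer of the amide should contract F3 to (1(10)E,3R,6S,7R)-15-norgermacra-1(10),11-dien-4-yne-3,6-diol F4.
   - A Mitsunobu reaction (PPh3, DIAD, 4-nitrobenzoic acid, THF, 0 °C) at the less hindered C3 carbinol inverts it to (1(10)E,3S,6S,7R)-6-hydroxy-15-norgermacra-1(10),11-dien-4-yn-3-yl 4-nitrobenzoate F5.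
   - K2CO3 in MeOH returns to the route at 21.

2. Step 7. While the aldehyde waits for a slowly formed and slowly reacting zinc alkynylide, the beta,gamma-alkene may slip into conjugation, the aldehyde may enolise, and the enantioselectivity may erode. In the fallback, the C3-C4 bond is made without stereocontrol and C3 is set afterwards by asymmetric reduction.
   - The fallback sets out from 12 and 13. Compound 13 is lithiated (n-BuLi, THF, -78 °C) to 3-chloroprop-1-ynyllithium F6.
   - F6 adds to 12 at -78 °C faster than enolisation and gives racemic (6E,10Z)-12-(tert-butyldimethylsilyloxy)-1-chloro-7,11-dimethyldodeca-6,10-dien-2-yn-4-ol F7.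
   - Buffered Dess-Martin oxidation gives (6E,10Z)-12-(tert-butyldimethylsilyloxy)-1-chloro-7,11-dimethyldodeca-6,10-dien-2-yn-4-one F8.
   - Noyori asymmetric transfer hydrogenation under base-free conditions (Ru[(S,S)-TsNCH(Ph)CH(Ph)NH](p-cymene), i-PrOH, rt) should reduce the ynone to the (S)-alcohol and rejoin the route at 15.

3. Step 9. Intermolecular O-alkylation (oligomerisation) may outrun ring closure, with the C3 alkoxide acting as a second nucleophilic site. Warming to speed up the closure invites an oxy-Cope shift of the sodium 3-oxido-1,5-enyne. In the fallback, the C3 oxygen is masked during the ring closure and released afterwards, so that the alkoxide tactic of step 10 is kept.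
   - The fallback sets out from 15. TBSCl and imidazole give (4S,6E,10Z)-4,12-bis(tert-butyldimethylsilyloxy)-1-chloro-7,11-dimethyldodeca-6,10-dien-2-yne F9.
   - Camphorsulfonic acid in MeOH at 0 °C cleaves only the primary allylic silyl ether and gives (2Z,6E,9S)-9-(tert-butyldimethylsilyloxy)-12-chloro-2,6-dimethyldodeca-2,6-dien-10-yn-1-ol F10.
   - NaH with n-Bu4NI under high dilution, now free to be heated, closes the ring to (5S,7E,11Z)-5-(tert-butyldimethylsilyloxy)-8,12-dimethyl-1-oxacyclotrideca-7,11-dien-3-yne F11.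
   - n-Bu4NF in THF removes the silyl group and rejoins the route at 18.

Further compounds
F1 | step 10 | (4R,6E,10Z)-12-(tert-butyldimethylsilyloxy)-1-chloro-7,11-dimethyldodeca-6,10-dien-2-yn-4-ol | O[C@@H](C#CCCl)C/C=C(\C)CC/C=C(/C)CO[Si](C)(C)C(C)(C)C
F2 | step 10 | (2Z,6E,9R)-12-chloro-2,6-dimethyldodeca-2,6-dien-10-yne-1,9-diol | O[C@@H](C#CCCl)C/C=C(\C)CC/C=C(/C)CO
F3 | step 10 | (5R,7E,11Z)-8,12-dimethyl-1-oxacyclotrideca-7,11-dien-3-yn-5-ol | O[C@@H]1C/C=C(\C)CC/C=C(/C)COCC#C1
F4 | step 10 | (1(10)E,3R,6S,7R)-15-norgermacra-1(10),11-dien-4-yne-3,6-diol | O[C@@H]1C/C=C(\C)CC[C@H](C(C)=C)[C@H](O)C#C1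
F5 | step 10 | (1(10)E,3S,6S,7R)-6-hydroxy-15-norgermacra-1(10),11-dien-4-yn-3-yl 4-nitrobenzoate | O=C(O[C@H]1C/C=C(\C)CC[C@H](C(C)=C)[C@H](O)C#C1)c1ccc(cc1)[N+](=O)[O-]
F6 | step 7 | 3-chloroprop-1-ynyllithium | [Li]C#CCCl
F7 | step 7 | racemic (6E,10Z)-12-(tert-butyldimethylsilyloxy)-1-chloro-7,11-dimethyldodeca-6,10-dien-2-yn-4-ol | OC(C#CCCl)C/C=C(\C)CC/C=C(/C)CO[Si](C)(C)C(C)(C)C
F8 | step 7 | (6E,10Z)-12-(tert-butyldimethylsilyloxy)-1-chloro-7,11-dimethyldodeca-6,10-dien-2-yn-4-one | O=C(C#CCCl)C/C=C(\C)CC/C=C(/C)CO[Si](C)(C)C(C)(C)C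
F9 | step 9 | (4S,6E,10Z)-4,12-bis(tert-butyldimethylsilyloxy)-1-chloro-7,11-dimethyldodeca-6,10-dien-2-yne | CC(C)(C)[Si](C)(C)O[C@H](C#CCCl)C/C=C(\C)CC/C=C(/C)CO[Si](C)(C)C(C)(C)C
F10 | step 9 | (2Z,6E,9S)-9-(tert-butyldimethylsilyloxy)-12-chloro-2,6-dimethyldodeca-2,6-dien-10-yn-1-ol | CC(C)(C)[Si](C)(C)O[C@H](C#CCCl)C/C=C(\C)CC/C=C(/C)CO
F11 | step 9 | (5S,7E,11Z)-5-(tert-butyldimethylsilyloxy)-8,12-dimethyl-1-oxacyclotrideca-7,11-dien-3-yne | CC(C)(C)[Si](C)(C)O[C@H]1C/C=C(\C)CC/C=C(/C)COCC#C1
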